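**Retrosynthetic overview**
- The target comes from 3-heneicosyl-2,5-dihydroxy-1,4-benzoquinone by O-methylation of the hydroxyl next to the ring C–H.
- Enabling feature: with the ring numbered C1(=O), C2(OH), C3(heneicosyl), C4(=O), C5(OMe), C6(H), it is the bis-enol of a cyclohexane-1,2,4,5-tetraone. Two vicinal dicarbonyl pairs (C1–C2 and C4–C5) are joined by two enolisable carbons (C3 and C6), so C2 can be delivered as an ester carbonyl and C3 is the α-carbon of the C4 ketone.
- Key disconnection C2–C3 (Dieckmann closure of an acyclic 2,4,5-trioxo ester), preceded in the same flask by C1–C6 (crossed Claisen). The only ring forms in one operation from pentacosane-2,3-dione (C25) and dimethyl oxalate, already at the quinone oxidation level.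
- Pentacosane-2,3-dione comes from pentacos-2-yne (Ru-catalysed alkyne oxidation), which comes from 1-bromodocosane (C22) and 1-propynyllithium (C3).

Key step: step 3

Remark: the target has no stereocentre and no stereogenic double bond outside the ring, so it is achiral and no stereocontrol is needed.

**Route**

Step 1
Reactants: 1 1-bromodocosane; 2 1-propynyllithium
Product: 3 pentacos-2-yne
Conditions: THF–DMPU, NaI (cat.), 0 °C to rt
Reagents that add atoms: none
Why: SN2 alkylation of a lithium acetylide with a primary bromide in a dipolar cosolvent should join the 22-carbon chain of 1 (its C1 becomes ring C3, the other 21 carbons the heneicosyl group) to the three carbons of 2 that become C4, C5 and C6, giving the C25 alkyne.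

Step 2
Reactants: 3 pentacos-2-yne
Product: 4 pentacosane-2,3-dione
Conditions: RuO2·xH2O (cat.), NaIO4, EtOAc–MeCN–H2O, rt
Reagents that add atoms: sodium periodate, [Na+].[O-]I(=O)(=O)=O
Why: Catalytic ruthenium tetroxide oxidation of an internal dialkyl alkyne should stop at the 1,2-dione when periodate is limited to a small excess, and the saturated chain is inert on this time scale.

Step 3
Reactants: 4 pentacosane-2,3-dione; 5 dimethyl oxalate
Product: 7 3-heneicosyl-2,5-dihydroxycyclohexa-2,5-diene-1,4-dione, via methyl 2,4,5-trioxoheptacosanoate 6 (not isolated)
Conditions: NaOMe (3.5 equiv), 5 (1.5 equiv), THF–MeOH, N2, 0 °C then reflux, slow addition of 4; then aq. HCl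
Reagents that add atoms: none
Why: Methoxide enolises the methyl group of 4 (the less hindered α-carbon, future C6) and the enolate is acylated by the non-enolisable diester 5 in a crossed Claisen condensation to give the enolate of 6; a second enolisation at the chain-bearing methylene (future C3) then lets that carbon attack the remaining ester carbonyl (future C2) and expel methoxide, and the cyclohexane-1,2,4,5-tetraone so formed is the keto tautomer of 7, held as its dianion until acidification. The closest known reaction types are the oxalate–ketone Claisen–Dieckmann annulation that gives cyclopentane-1,2,4-triones and the base-induced cyclodimerisation of α-keto esters to 3,6-dialkyl-2,5-dihydroxy-1,4-benzoquinones. The one ring closes in a 6-exo-trig Dieckmann mode, the enolate carbon adding to an ester carbonyl whose C=O lies outside the forming ring. No stereocentre is created, since C3 and C6 both end as sp2 carbons of the bis-enol. The step needs cross-acylation to beat self-aldol condensation of the dione and C-acylation to beat O-acylation: the former is secured by keeping 5 and base in excess while 4 is added slowly, the latter by the reversibility of all steps under methoxide, which drains the mixture into the doubly vinylogous carboxylate of 7 as the thermodynamic sink. All four ring oxygens arrive at the final oxidation level, so no redox step follows.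

Step 4
Reactants: 7 3-heneicosyl-2,5-dihydroxycyclohexa-2,5-diene-1,4-dione
Product: 8 3-heneicosyl-2-hydroxy-5-methoxycyclohexa-2,5-diene-1,4-dione
Conditions: MeOH–THF, H2SO4 (cat.), 50 °C, stopped when 7 is consumed
Reagents that add atoms: methanol, CO
Why: Acid-catalysed vinylogous Fischer etherification of a hydroxyquinone should place the methyl group on the oxygen flanked by C6–H, because methanol adds there faster than at the carbon shielded by the heneicosyl chain and the reversible conditions also favour the ether whose methoxy group can stay coplanar with the ring.

**Compound list**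
1 | 1-bromodocosane | BrCCCCCCCCCCCCCCCCCCCCCC | starting material
2 | 1-propynyllithium | [Li]C#CC | starting material
3 | pentacos-2-yne | CC#CCCCCCCCCCCCCCCCCCCCCCC | intermediate
4 | pentacosane-2,3-dione | CC(=O)C(=O)CCCCCCCCCCCCCCCCCCCCCC | intermediate
5 | dimethyl oxalate | COC(=O)C(=O)OC | starting material
6 | methyl 2,4,5-trioxoheptacosanoate (formed as its sodium enolate, not isolated) | COC(=O)C(=O)CC(=O)C(=O)CCCCCCCCCCCCCCCCCCCCCC | intermediate
7 | 3-heneicosyl-2,5-dihydroxycyclohexa-2,5-diene-1,4-dione | CCCCCCCCCCCCCCCCCCCCCC1=C(O)C(=O)C=C(O)C1=O | intermediate
8 | 3-heneicosyl-2-hydroxy-5-methoxycyclohexa-2,5-diene-1,4-dione | CCCCCCCCCCCCCCCCCCCCCC1=C(O)C(=O)C=C(OC)C1=O | target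

Total step count: 4
Longest linear sequence: 4 steps (1 → 3 → 4 → 7 → 8)

**Steps most likely to fail**

1. Step 3. Self-aldol condensation of the dione may outrun oxalylation, or the sequence may stall after the first acylation because the second enolisation of the already anionic intermediate is slow. The fallback buys the ring instead of building it; it sets out from 1 and comes back at 7. Dehydrobromination of 1 (t-BuOK, THF, E2) should give docos-1-ene F1. Ozonolysis (O3, CH2Cl2–MeOH, −78 °C; then Me2S) should give heneicosanal F2. Proline-catalysed three-component reductive alkylation of commercial 2,5-dihydroxy-1,4-benzoquinone (used in excess) with F2 and Hantzsch ester in CH2Cl2 (Knoevenagel condensation, then transfer hydrogenation of the quinone methide) should deliver 7.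

2. Step 4. Site selectivity between the two vinylogous acid hydroxyls may be poor, or methylation may run on to the diether. The fallback sets out from 7 and comes back at 8. Exhaustive methylation (Me2SO4, K2CO3, acetone, reflux) should give 3-heneicosyl-2,5-dimethoxycyclohexa-2,5-diene-1,4-dione F3. Selective acid hydrolysis (70% HClO4, dioxane, rt) of the vinylogous ester next to the chain, whose methoxy group is twisted out of conjugation, should then give 8.

3. Step 2. Over-oxidation may cleave the bond between the two carbonyl carbons to carboxylic acids. The fallback sets out from 3 and comes back at 4. Lindlar semi-hydrogenation (H2, Pd/CaCO3–Pb, quinoline, hexane) should give (Z)-pentacos-2-ene F4. Upjohn dihydroxylation (OsO4 cat., NMO, acetone–H2O), a syn addition to the Z-alkene, should give racemic (2R,3S)-pentacosane-2,3-diol F5. Double Swern oxidation (oxalyl chloride, DMSO, Et3N, CH2Cl2, −78 °C) should give 4 without C–C cleavage.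

**Further compounds**
F1 | step 3 | docos-1-ene | C=CCCCCCCCCCCCCCCCCCCCC
F2 | step 3 | heneicosanal | O=CCCCCCCCCCCCCCCCCCCCC
F3 | step 4 | 3-heneicosyl-2,5-dimethoxycyclohexa-2,5-diene-1,4-dione | CCCCCCCCCCCCCCCCCCCCCC1=C(OC)C(=O)C=C(OC)C1=O
F4 | step 2 | (Z)-pentacos-2-ene | C/C=C\CCCCCCCCCCCCCCCCCCCCCC
F5 | step 2 | rac-(2R,3S)-pentacosane-2,3-diol | C[C@@H](O)[C@@H](O)CCCCCCCCCCCCCCCCCCCCCC
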